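**Retrosynthetic overview**
1. The target is a linear tetraester A–B–C–D: A = (R)-3,4-dihydroxybutanoyl, B = (R)-3-oxybutanoyl, C = 2,4-dihydroxy-6-[(R)-2-oxypropyl]benzoyl, D = (S)-3-oxybutanoic acid.
2. Key and last disconnection: the alkyl C–O bond between the resorcylate oxygen and C3 of D. This leads back to the free acid A–B–C–CO2H and (R)-β-butyrolactone. The SN2 opening inverts (R) to (S) and leaves the terminal CO2H unprotected.
3. Ar–CO2H comes from Ar–I by Pd hydroxycarbonylation. The B–C ester C–O bond comes from the iodo alcohol of unit C and the A–B acid.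
4. The A–B acid comes from an acetonide-protected A acid chloride and unprotected (R)-3-hydroxybutanoic acid. The iodo alcohol comes from an aryl Grignard reagent and (R)-propylene oxide, followed by iodination.
5. No ring is built. The arene and the dioxolane protecting ring are bought, and the oxirane and β-lactone rings are only opened.

Assumption: the SMILES is read as drawn, giving A (R), B (R), C (R), D (S). Compounds 1, 2, 6, 9 and 15 are taken as catalogue items.

**Step 1**
Reactants: 1 1,3-bis(benzyloxy)-5-bromobenzene; 2 (R)-propylene oxide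
Product: 4 (2R)-1-[3,5-bis(benzyloxy)phenyl]propan-2-ol, via arylmagnesium bromide 3 (not isolated)
Conditions: Mg, cat. I2, THF, reflux; then CuI (10 mol %), 2 (1.3 equiv), THF, −30 → 0 °C; aq. NH4Cl
Reagents that add atoms: none
Why: Copper-catalysed Grignard opening of a terminal epoxide is an SN2 attack at the unsubstituted CH2, so the C–O bond at the stereocentre of 2 is untouched and 4 keeps the (R) configuration of unit C.

**Step 2**
Reactants: 4 (2R)-1-[3,5-bis(benzyloxy)phenyl]propan-2-ol
Product: 5 (2R)-1-[3,5-bis(benzyloxy)-2-iodophenyl]propan-2-ol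
Conditions: NIS (1.05 equiv), MeCN, 0 °C → rt, dark
Reagents that add atoms: N-iodosuccinimide, O=C1CCC(=O)N1I
Why: Electrophilic aromatic iodination goes para to one benzyloxy group and next to the side chain because the site between the two benzyloxy groups is more crowded, and the free alcohol and benzyl ethers are inert to NIS.

**Step 3**
Reactants: 6 2-[(4R)-2,2-dimethyl-1,3-dioxolan-4-yl]ethanol
Product: 8 2-[(4R)-2,2-dimethyl-1,3-dioxolan-4-yl]acetic acid, via dioxolanylacetaldehyde 7 (not isolated)
Conditions: TEMPO (7 mol %), NaOCl (2 mol %), NaClO2 (2 equiv), MeCN/phosphate buffer pH 6.7, 35 °C; citric acid to pH 4, 0 °C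
Reagents that add atoms: sodium chlorite, [Na+].[O-]Cl=O
Why: TEMPO/chlorite oxidation takes the primary alcohol through the aldehyde to the acid at near-neutral pH, which spares the acetonide and the (R) centre of unit A brought in with 6.

**Step 4**
Reactants: 8 2-[(4R)-2,2-dimethyl-1,3-dioxolan-4-yl]acetic acid; 9 (R)-3-hydroxybutanoic acid
Product: 11 (3R)-3-({2-[(4R)-2,2-dimethyl-1,3-dioxolan-4-yl]acetyl}oxy)butanoic acid, via dioxolanylacetyl chloride 10 (not isolated)
Conditions: 1-chloro-N,N,2-trimethylprop-1-en-1-amine (Ghosez reagent, 1.05 equiv), CH2Cl2, 0 °C, 1 h; then 9 (1.3 equiv), pyridine (3 equiv), CH2Cl2, −20 → 0 °C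
Reagents that add atoms: none
Why: HCl-free acid chloride formation followed by Einhorn-type O-acylation in pyridine, as practised for 3-acyloxy fatty acids, joins A to the 3-OH of the unprotected hydroxy acid, so no carboxyl protecting group is needed and neither stereocentre is touched.

**Step 5**
Reactants: 5 (2R)-1-[3,5-bis(benzyloxy)-2-iodophenyl]propan-2-ol; 11 (3R)-3-({2-[(4R)-2,2-dimethyl-1,3-dioxolan-4-yl]acetyl}oxy)butanoic acid
Product: 12 (2R)-1-[3,5-bis(benzyloxy)-2-iodophenyl]propan-2-yl (3R)-3-({2-[(4R)-2,2-dimethyl-1,3-dioxolan-4-yl]acetyl}oxy)butanoate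
Conditions: DIC (1.3 equiv), DPTS (0.3 equiv), CH2Cl2, 0 °C → rt
Reagents that add atoms: none
Why: Carbodiimide (Steglich-type) esterification acylates the oxygen of 5 with retention at the carbinol carbon, and the buffered DMAP·TsOH catalyst keeps E1cB loss of the β-acyloxy group to a crotonate low.

**Step 6**
Reactants: 12 aryl iodide triester
Product: 13 2,4-bis(benzyloxy)-6-[(2R)-2-{[(3R)-3-({2-[(4R)-2,2-dimethyl-1,3-dioxolan-4-yl]acetyl}oxy)butanoyl]oxy}propyl]benzoic acid
Conditions: Pd(OAc)2 (5 mol %), Xantphos (6 mol %), CO (3 bar), H2O (10 equiv), Et3N (2.5 equiv), DMF, 70 °C; citric acid work-up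
Reagents that add atoms: carbon monoxide, [C-]#[O+]; water, O
Why: Palladium-catalysed hydroxycarbonylation (oxidative addition, CO insertion, hydrolysis of the acyl-palladium) turns the aryl iodide into the benzoic acid under conditions that leave alkyl esters, benzyl ethers and the acetonide intact.

**Step 7**
Reactants: 13 protected benzoic acid
Product: 14 2,4-dihydroxy-6-[(2R)-2-{[(3R)-3-{[(3R)-3,4-dihydroxybutanoyl]oxy}butanoyl]oxy}propyl]benzoic acid
Conditions: H2 (1 atm), 10 % Pd/C, THF/AcOH/H2O 1:3:1, 20 °C, 20 h; filter, freeze-dry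
Reagents that add atoms: none
Why: Hydrogenolysis of both aryl benzyl ethers and hydrolysis of the terminal isopropylidene acetal run in one pot, and a weak acid at 20 °C is too mild for γ-lactonisation of the 3,4-dihydroxybutanoate, ester cleavage or decarboxylation, so no stereocentre is touched.

**Step 8**
Reactants: 14 free resorcylic acid A–B–C–CO2H; 15 (R)-β-butyrolactone
Product: 17 target, via Proton Sponge-H resorcylate salt 16 (not isolated)
Conditions: 15 (3 equiv), Proton Sponge (1.0 equiv), Proton Sponge·HNTf2 (1.0 equiv), dry MeCN (1 M), 45 °C, 36 h; pH 3 citrate wash, reversed-phase chromatography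
Reagents that add atoms: none
Why: Proposed new method: a pKa-gated single-insertion SN2 (alkyl–oxygen) opening of a β-lactone by a salicylate-type carboxylate, in which the non-nucleophilic buffer Proton Sponge/Proton Sponge-H+ (pKa about 18.6 in MeCN), which donates no hydrogen bond, ionises only the internally hydrogen-bonded resorcylic acid 14 (about 17) to carboxylate 16, whose sterically exposed oxygen attacks C4 of 15 from the back side with release of ring strain, forming the aryl ester C–O bond, inverting (R) to the required (S) centre and uncovering the terminal CO2H, while the newly formed aliphatic carboxylate (acid pKa about 23) is reprotonated at once by the buffer and cannot start a second insertion, the weakly basic nucleophile disfavours α-deprotonation to crotonate, and neutral phenol and alcohol groups do not attack the alkyl carbon; the closest known reaction type is the carboxylate-initiated anionic ring-opening polymerisation of β-butyrolactone, which uses the same alkyl–oxygen scission with inversion but is not stopped after one unit.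

**Compound list**
1 | 1,3-bis(benzyloxy)-5-bromobenzene | Brc1cc(OCc2ccccc2)cc(OCc2ccccc2)c1 | starting material
2 | (R)-propylene oxide, (2R)-2-methyloxirane | C[C@@H]1CO1 | starting material
3 | [3,5-bis(benzyloxy)phenyl]magnesium bromide | Br[Mg]c1cc(OCc2ccccc2)cc(OCc2ccccc2)c1 | intermediate
4 | (2R)-1-[3,5-bis(benzyloxy)phenyl]propan-2-ol | C[C@@H](O)Cc1cc(OCc2ccccc2)cc(OCc2ccccc2)c1 | intermediate
5 | (2R)-1-[3,5-bis(benzyloxy)-2-iodophenyl]propan-2-ol | C[C@@H](O)Cc1cc(OCc2ccccc2)cc(OCc2ccccc2)c1I | intermediate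
6 | 2-[(4R)-2,2-dimethyl-1,3-dioxolan-4-yl]ethanol | CC1(C)OC[C@@H](CCO)O1 | starting material
7 | 2-[(4R)-2,2-dimethyl-1,3-dioxolan-4-yl]acetaldehyde | CC1(C)OC[C@@H](CC=O)O1 | intermediate
8 | 2-[(4R)-2,2-dimethyl-1,3-dioxolan-4-yl]acetic acid | CC1(C)OC[C@@H](CC(=O)O)O1 | intermediate
9 | (R)-3-hydroxybutanoic acid | C[C@@H](O)CC(=O)O | starting material
10 | 2-[(4R)-2,2-dimethyl-1,3-dioxolan-4-yl]acetyl chloride | CC1(C)OC[C@@H](CC(=O)Cl)O1 | intermediate
11 | (3R)-3-({2-[(4R)-2,2-dimethyl-1,3-dioxolan-4-yl]acetyl}oxy)butanoic acid | C[C@H](CC(=O)O)OC(=O)C[C@@H]1COC(C)(C)O1 | intermediate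
12 | (2R)-1-[3,5-bis(benzyloxy)-2-iodophenyl]propan-2-yl (3R)-3-({2-[(4R)-2,2-dimethyl-1,3-dioxolan-4-yl]acetyl}oxy)butanoate | C[C@H](CC(=O)O[C@H](C)Cc1cc(OCc2ccccc2)cc(OCc2ccccc2)c1I)OC(=O)C[C@@H]1COC(C)(C)O1 | intermediate
13 | 2,4-bis(benzyloxy)-6-[(2R)-2-{[(3R)-3-({2-[(4R)-2,2-dimethyl-1,3-dioxolan-4-yl]acetyl}oxy)butanoyl]oxy}propyl]benzoic acid | C[C@H](CC(=O)O[C@H](C)Cc1cc(OCc2ccccc2)cc(OCc2ccccc2)c1C(=O)O)OC(=O)C[C@@H]1COC(C)(C)O1 | intermediate
14 | 2,4-dihydroxy-6-[(2R)-2-{[(3R)-3-{[(3R)-3,4-dihydroxybutanoyl]oxy}butanoyl]oxy}propyl]benzoic acid | C[C@H](CC(=O)O[C@H](C)Cc1cc(O)cc(O)c1C(=O)O)OC(=O)C[C@@H](O)CO | intermediate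
15 | (R)-β-butyrolactone, (4R)-4-methyloxetan-2-one | C[C@@H]1CC(=O)O1 | starting material
16 | 8-(dimethylamino)-N,N-dimethylnaphthalen-1-aminium salt of the carboxylate of 14 | C[C@H](CC(=O)O[C@H](C)Cc1cc(O)cc(O)c1C(=O)[O-])OC(=O)C[C@@H](O)CO.CN(C)c1cccc2cccc([NH+](C)C)c12 | intermediate
17 | target | C[C@H](CC(=O)O[C@H](C)Cc1cc(O)cc(O)c1C(=O)O[C@@H](C)CC(=O)O)OC(=O)C[C@@H](O)CO | target

**Step count and risks**
Total steps: 8. Longest linear sequence: 6 (steps 3-4-5-6-7-8, and equally 1-2-5-6-7-8).

Step 8 (the new step) carries the most risk.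
- A weakly nucleophilic carboxylate must attack a secondary carbon, so the reaction may be slow.
- A second insertion may leak in near full conversion.
- Lactone 15 may isomerise to crotonic acid.
- Acid 14 may decarboxylate, or its diol ester may γ-lactonise, during the long warm reaction.

The fallback uses known chemistry, sets out from 13 and comes back at 17. Mitsunobu esterification of 13 with commercial benzyl (R)-3-hydroxybutanoate (C[C@@H](O)CC(=O)OCc1ccccc1; DIAD, PPh3, toluene, 0 °C → rt) inverts the carbinol centre. This gives the fully protected benzyl ester of the target F1. The conditions of step 7 (H2, Pd/C, THF/AcOH/H2O) then remove three benzyl groups and the acetonide to give 17.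

Step 6 is the second risk. The aryl iodide is electron-rich and has two ortho substituents, so carbonylation may stall or give hydrodeiodination. Et3N at 70 °C may also eliminate the β-acyloxy ester. The fallback replaces metal-catalysed carbonylation with electrophilic formylation and oxidation. It sets out from 4 (step 2 is skipped) and comes back at 13.
- DIC/DPTS esterification of 4 with 11 gives the iodine-free ester F2.
- Vilsmeier–Haack formylation (POCl3, DMF, 0 → 50 °C, aq. NaOAc work-up) para to one benzyloxy group gives the aldehyde F3.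
- Pinnick oxidation (NaClO2, NaH2PO4, 2-methyl-2-butene, t-BuOH/H2O) gives 13.

Step 4 is the third risk. The free carboxyl group of 9 can be acylated, which can lead to anhydride scrambling and B–B oligomers. The fallback masks this carboxyl group. It sets out from 8 and comes back at 11. DIC/DPTS esterification of 8 with commercial benzyl (R)-3-hydroxybutanoate gives the benzyl ester of the A–B acid F4. Neutral hydrogenolysis (H2, Pd/C, EtOAc, rt) leaves the acetonide in place and gives 11.

**Further compounds**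
F1 | step 8 | benzyl (3S)-3-({2,4-bis(benzyloxy)-6-[(2R)-2-{[(3R)-3-({2-[(4R)-2,2-dimethyl-1,3-dioxolan-4-yl]acetyl}oxy)butanoyl]oxy}propyl]benzoyl}oxy)butanoate | C[C@H](CC(=O)O[C@H](C)Cc1cc(OCc2ccccc2)cc(OCc2ccccc2)c1C(=O)O[C@@H](C)CC(=O)OCc3ccccc3)OC(=O)C[C@@H]4COC(C)(C)O4
F2 | step 6 | (2R)-1-[3,5-bis(benzyloxy)phenyl]propan-2-yl (3R)-3-({2-[(4R)-2,2-dimethyl-1,3-dioxolan-4-yl]acetyl}oxy)butanoate | C[C@H](CC(=O)O[C@H](C)Cc1cc(OCc2ccccc2)cc(OCc2ccccc2)c1)OC(=O)C[C@@H]1COC(C)(C)O1
F3 | step 6 | (2R)-1-[3,5-bis(benzyloxy)-2-formylphenyl]propan-2-yl (3R)-3-({2-[(4R)-2,2-dimethyl-1,3-dioxolan-4-yl]acetyl}oxy)butanoate | C[C@H](CC(=O)O[C@H](C)Cc1cc(OCc2ccccc2)cc(OCc2ccccc2)c1C=O)OC(=O)C[C@@H]1COC(C)(C)O1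
F4 | step 4 | benzyl (3R)-3-({2-[(4R)-2,2-dimethyl-1,3-dioxolan-4-yl]acetyl}oxy)butanoate | C[C@H](CC(=O)OCc1ccccc1)OC(=O)C[C@@H]1COC(C)(C)O1
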